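Ring C (C8, C9, C11–C14; abietane locants, C10 quaternary, C5 isopropenyl-bearing, C7 ketone) is hexasubstituted, with para hydroxyls at C11 and C14 enclosing OMe at C12 and isopropyl at C13, and with C9 joined to quaternary C10; the strategy rests on building this ring de novo.
Ring C is cut at C8–C14 (6π closure of a dienylketene) and at C9–C11 (alkenyllithium plus 3-isopropyl-4-methoxycyclobutenedione), so it derives from the C8=C9 alkene of ring B and a squarate four-carbon unit.
Ring B comes intact from (R)-carvone: its isopropenyl group is degraded with retention to a C7 silyloxy group, which directs the new isopropenyl to C5 (trans cuprate addition) and the allyl group to C10 (anti to isopropenyl), and is finally oxidised to the C7 ketone.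
Ring order: ring B (chiral pool), then the four-membered ring at C9, then ring C by thermal ring expansion; the acid and C7 ketone are set at the quinone stage and dithionite returns the hydroquinone.

Key step: step 13

Step 1
Reactants: 1 (R)-(−)-carvone
Product: 4 (R)-5-acetoxy-2-methylcyclohex-2-en-1-one, via methoxy hydroperoxide 2 (not isolated), via peracetate 3 (not isolated)
Conditions: O3, CH2Cl2/MeOH, −78 °C; then Ac2O, Et3N, DMAP (cat.), −78 °C to rt
Reagents that add atoms: ozone [O-][O+]=O; methanol CO; acetic anhydride CC(=O)OC(C)=O (its acetyl group is held in 3 only)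
Why: Ozone should attack only the electron-rich isopropenyl alkene, methanol traps the carbonyl oxide as 2, and peracetate 3 undergoes Criegee rearrangement in which the ring carbon migrates to oxygen with retention (acetate then demethylates the dioxacarbenium ion), so the carvone stereocentre becomes the acetoxy carbon unchanged.

Step 2
Reactants: 4 (R)-5-acetoxy-2-methylcyclohex-2-en-1-one
Product: 5 (R)-5-hydroxy-2-methylcyclohex-2-en-1-one
Conditions: K2CO3 (cat.), MeOH, 0 °C
Reagents that add atoms: none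
Why: Base-catalysed transesterification removes the acetyl group, and low temperature with catalytic carbonate should keep β-elimination of the β-oxygenated ketone (toward o-cresol) slow; the stereocentre is not involved.

Step 3
Reactants: 5 (R)-5-hydroxy-2-methylcyclohex-2-en-1-one
Product: 6 (R)-5-(tert-butyldimethylsilyloxy)-2-methylcyclohex-2-en-1-one
Conditions: TBSCl, imidazole, DMF, 0 °C to rt
Reagents that add atoms: tert-butyldimethylsilyl chloride CC(C)(C)[Si](C)(C)Cl
Why: Standard imidazole-promoted silylation of a secondary alcohol gives an ether that tolerates the organometallic steps and blocks β-elimination.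

Step 4
Reactants: 6 (R)-5-(tert-butyldimethylsilyloxy)-2-methylcyclohex-2-en-1-one; 7 isopropenylmagnesium bromide
Product: 8 (3S,5R)-5-(tert-butyldimethylsilyloxy)-2-methyl-3-(prop-1-en-2-yl)-1-(trimethylsilyloxy)cyclohex-1-ene (isopropenyl trans to OTBS)
Conditions: CuBr·SMe2 (20 mol %), TMSCl, HMPA, THF, −78 °C; Et3N, cold aq NaHCO3
Reagents that add atoms: chlorotrimethylsilane C[Si](C)(C)Cl
Why: Copper-catalysed, TMSCl-accelerated conjugate addition of the Grignard reagent proceeds by axial attack on the half-chair with the C5 silyloxy group pseudo-equatorial, placing isopropenyl trans to OTBS (sets abietane C5), and silyl trapping fixes the enolate regiochemistry before it can equilibrate or eliminate.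

Step 5
Reactants: 8 silyl enol ether from step 4; 9 allyl bromide
Product: 11 (2S,3S,5R)-2-allyl-5-(tert-butyldimethylsilyloxy)-2-methyl-3-(prop-1-en-2-yl)cyclohexan-1-one, via lithium enolate 10 (not isolated)
Conditions: MeLi, THF, 0 °C; then 9, DMPU, −78 to 0 °C
Reagents that add atoms: methyllithium [Li]C (its lithium is held in 10 only)
Why: MeLi cleaves the O–SiMe3 bond to the regiodefined tetrasubstituted lithium enolate, which is C-allylated anti to the neighbouring isopropenyl group (held pseudo-axial by A(1,2) strain with the enolate methyl), so the quaternary centre (abietane C10) forms with methyl cis and allyl trans to isopropenyl.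

Step 6
Reactants: 11 allyl ketone from step 5
Product: 13 (2S,3S,5R)-5-(tert-butyldimethylsilyloxy)-2-(3-hydroxypropyl)-2-methyl-3-(prop-1-en-2-yl)cyclohexan-1-one, via pinacol boronate 12 (not isolated)
Conditions: HBpin, RhCl(PPh3)3 (3 mol %), CH2Cl2, rt; then NaBO3·4H2O, THF/H2O, rt
Reagents that add atoms: pinacolborane CC1(C)OBOC1(C)C (held in 12 only); sodium perborate [Na+].[O-]OB=O
Why: Rhodium-catalysed hydroboration is steeply sensitive to alkene substitution and outruns uncatalysed carbonyl reduction, so only the monosubstituted allyl terminus should be borylated anti-Markovnikov, whereas uncatalysed dialkylboranes such as 9-BBN discriminate poorly between vinyl and isopropenyl groups; perborate then oxidises the C–B bond without exposing the β-silyloxy ketone to hydroxide.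

Step 7
Reactants: 13 hydroxy ketone from step 6
Product: 14 (2S,3S,5R)-5-(tert-butyldimethylsilyloxy)-2-[3-(tert-butyldimethylsilyloxy)propyl]-2-methyl-3-(prop-1-en-2-yl)cyclohexan-1-one
Conditions: TBSCl, imidazole, DMF, rt
Reagents that add atoms: tert-butyldimethylsilyl chloride CC(C)(C)[Si](C)(C)Cl
Why: Silylation of the primary alcohol is fast, and any cyclic hemiketal of the δ-hydroxy ketone is drained through the open form.

Step 8
Reactants: 14 bis-silyl ketone from step 7
Product: 15 hydrazone of 14 (C=N–NH2 at abietane C9, ring stereocentres unchanged)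
Conditions: N2H4·H2O (excess), Et3N, EtOH, 80 °C
Reagents that add atoms: hydrazine hydrate NN.O
Why: Hydrazone condensation needs forcing conditions because the carbonyl is flanked by the quaternary carbon; excess hydrazine suppresses azine formation and the silyloxy group is a poor leaving group under these weakly basic conditions.

Step 9
Reactants: 15 hydrazone from step 8
Product: 16 (3R,5S,6S)-3-(tert-butyldimethylsilyloxy)-6-[3-(tert-butyldimethylsilyloxy)propyl]-1-iodo-6-methyl-5-(prop-1-en-2-yl)cyclohex-1-ene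
Conditions: I2, 1,1,3,3-tetramethylguanidine, THF/Et2O, 0 °C to rt (hydrazone added to the iodine/base solution)
Reagents that add atoms: iodine II
Why: In the Barton vinyl iodide synthesis iodine oxidises the hydrazone to a diazoalkane, and iodination with loss of N2 gives an α-iodo cation that can lose a proton only from C8, the sole α-carbon bearing hydrogen, so the C8=C9 iodoalkene is the only regioisomer possible.

Step 10
Reactants: 17 dimethyl squarate; 18 isopropylmagnesium chloride
Product: 19 4-hydroxy-2,3-dimethoxy-4-(propan-2-yl)cyclobut-2-en-1-one (racemic)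
Conditions: THF, −78 °C; aq NH4Cl
Reagents that add atoms: none
Why: 1,2-Addition of the Grignard reagent to one of the two equivalent, strained and highly electrophilic carbonyl groups of the squarate stops at mono-addition at low temperature.

Step 11
Reactants: 19 squarate adduct from step 10
Product: 21 3-methoxy-4-(propan-2-yl)cyclobut-3-ene-1,2-dione, via trifluoroacetate 20 (not isolated)
Conditions: (CF3CO)2O, Et2O, −78 to 0 °C; then H2O, aq NaHCO3
Reagents that add atoms: trifluoroacetic anhydride O=C(OC(=O)C(F)(F)F)C(F)(F)F (held in 20 only); water O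
Why: Trifluoroacetylation makes the tertiary hydroxyl a leaving group, ionisation gives a methoxy-stabilised cyclobutenyl cation, and hydrolysis at the oxocarbenium carbon expels methanol, transposing the carbonyl to give the alkyl(methoxy)cyclobutenedione.

Step 12
Reactants: 16 vinyl iodide from step 9; 21 3-methoxy-4-(propan-2-yl)cyclobut-3-ene-1,2-dione
Product: 23 4-hydroxy-3-methoxy-2-(propan-2-yl)-4-[(3R,5S,6S)-3-(tert-butyldimethylsilyloxy)-6-[3-(tert-butyldimethylsilyloxy)propyl]-6-methyl-5-(prop-1-en-2-yl)cyclohex-1-en-1-yl]cyclobut-2-en-1-one (both carbinol epimers), via alkenyllithium 22 (not isolated)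
Conditions: t-BuLi (2.0 equiv), Et2O, −78 °C; cannulated into 21 (1.5 equiv), THF, −78 °C; aq NH4Cl at −78 °C
Reagents that add atoms: tert-butyllithium [Li]C(C)(C)C (its lithium is held in 22 only)
Why: Iodine–lithium exchange gives the C9 alkenyllithium, which should add 1,2 to the ketone-like carbonyl (the one attached to the methoxy-bearing carbon) in preference to the less electrophilic vinylogous ester carbonyl, forming the C9–C11 bond; the new carbinol centre is uncontrolled but becomes aromatic C11.

Step 13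
Reactants: 23 4-alkenyl-4-hydroxycyclobutenone from step 12
Product: 26 (1S,2S,4R)-4-(tert-butyldimethylsilyloxy)-1-[3-(tert-butyldimethylsilyloxy)propyl]-7-methoxy-1-methyl-6-(propan-2-yl)-2-(prop-1-en-2-yl)-1,2,3,4-tetrahydronaphthalene-5,8-diol (the 11,14-hydroquinone), via dienylketene 24 (not isolated), via cyclohexadienone 25 (not isolated)
Conditions: degassed p-xylene, 135 °C, argon
Reagents that add atoms: none
Why: Heating triggers conrotatory 4π electrocyclic opening of the cyclobutenone (the C11–C14 bond breaks) to dienylketene 24, the hydroxyl turning outward (donor torquoselectivity) so that the cyclohexenyl group lies cis to the ketene. Ring C then closes by thermal disrotatory 6π electrocyclisation, ketene carbon C14 bonding to C8 in an all-carbon six-membered closure, and enolisation of the C8–H of dienone 25 aromatises it irreversibly to the 11,14-hydroquinone. This is the Moore rearrangement of 4-alkenyl-4-hydroxycyclobutenones, applied here to an alkenyl group flanked by a quaternary carbon. No lasting stereocentre is created, since the carbinol carbon and the transient C8 centre both become sp2, while C5, C7 and C10 are untouched. The selectivities needed are outward rotation of the hydroxyl, which is secured electronically, and the substituent order C9, C11-OH, C12-OMe, C13-isopropyl, C14-OH, C8, which is fixed by the regiochemistry of step 12. The C9–C10 linkage is therefore an ordinary ring-B bond from the outset and is never forged by arylation at a crowded centre.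

Step 14
Reactants: 26 hydroquinone from step 13 (used crude)
Product: 27 (5R,7S,8S)-5-(tert-butyldimethylsilyloxy)-8-[3-(tert-butyldimethylsilyloxy)propyl]-2-methoxy-8-methyl-3-(propan-2-yl)-7-(prop-1-en-2-yl)-5,6,7,8-tetrahydronaphthalene-1,4-dione (the 11,14-quinone)
Conditions: Ag2O, MgSO4, Et2O, rt
Reagents that add atoms: none
Why: Silver oxide dehydrogenates the electron-rich hydroquinone to the p-quinone, which is stable to air and to the oxidants used later.

Step 15
Reactants: 27 quinone from step 14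
Product: 28 (5R,7S,8S)-5-hydroxy-8-(3-hydroxypropyl)-2-methoxy-8-methyl-3-(propan-2-yl)-7-(prop-1-en-2-yl)-5,6,7,8-tetrahydronaphthalene-1,4-dione
Conditions: HF·pyridine, pyridine/THF, 0 °C to rt
Reagents that add atoms: none
Why: Buffered fluoride cleaves both Si–O bonds, while the quinone, the vinylogous ester OMe and the isopropenyl group are inert to HF·pyridine.

Step 16
Reactants: 28 quinone diol from step 15
Product: 29 3-[(1S,2S)-7-methoxy-1-methyl-4,5,8-trioxo-6-(propan-2-yl)-2-(prop-1-en-2-yl)-1,2,3,4,5,8-hexahydronaphthalen-1-yl]propanal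
Conditions: Dess–Martin periodinane (3 equiv), NaHCO3, CH2Cl2, rt
Reagents that add atoms: none
Why: Dess–Martin oxidation converts the primary alcohol to the aldehyde and the C7 alcohol to the ketone, erasing the relay stereocentre; any 7-oxo hydroquinone formed from 28 by internal redox tautomerisation is taken to the same product by the excess oxidant.

Step 17
Reactants: 29 keto aldehyde from step 16
Product: 30 3-[(1S,2S)-7-methoxy-1-methyl-4,5,8-trioxo-6-(propan-2-yl)-2-(prop-1-en-2-yl)-1,2,3,4,5,8-hexahydronaphthalen-1-yl]propanoic acid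
Conditions: NaClO2, NaH2PO4, 2-methyl-2-butene, t-BuOH/H2O, 0 °C to rt
Reagents that add atoms: sodium chlorite [Na+].[O-]Cl=O
Why: Pinnick oxidation is selective for the aldehyde; 2-methyl-2-butene scavenges HOCl so the isopropenyl group is spared, and a peroxide scavenger is avoided because it would epoxidise the quinone.

Step 18
Reactants: 30 quinone keto acid from step 17
Product: 31 3-[(1S,2S)-5,8-dihydroxy-7-methoxy-1-methyl-4-oxo-6-(propan-2-yl)-2-(prop-1-en-2-yl)-1,2,3,4-tetrahydronaphthalen-1-yl]propanoic acid (CNP0249049.1)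
Conditions: Na2S2O4, EtOAc/H2O, rt; dilute HCl to pH 3, argon
Reagents that add atoms: none
Why: Dithionite reduces only the quinone, and the resulting hydroquinone should resist re-oxidation because the C7 carbonyl withdraws electron density and hydrogen-bonds to the C14 hydroxyl.

Compound list
1 | (R)-(−)-carvone | CC1=CC[C@@H](C(C)=C)CC1=O | starting material
2 | (5R)-5-(1-hydroperoxy-1-methoxyethyl)-2-methylcyclohex-2-en-1-one (side-chain epimers) | CC1=CC[C@@H](C(C)(OC)OO)CC1=O | intermediate (not isolated)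
3 | (5R)-5-[1-(acetylperoxy)-1-methoxyethyl]-2-methylcyclohex-2-en-1-one | CC1=CC[C@@H](C(C)(OC)OOC(C)=O)CC1=O | intermediate (not isolated)
4 | (R)-5-acetoxy-2-methylcyclohex-2-en-1-one | CC1=CC[C@@H](OC(C)=O)CC1=O | intermediate
5 | (R)-5-hydroxy-2-methylcyclohex-2-en-1-one | CC1=CC[C@@H](O)CC1=O | intermediate
6 | (R)-5-(tert-butyldimethylsilyloxy)-2-methylcyclohex-2-en-1-one | CC1=CC[C@@H](O[Si](C)(C)C(C)(C)C)CC1=O | intermediate
7 | isopropenylmagnesium bromide | C=C(C)[Mg]Br | starting material
8 | (3S,5R)-5-(tert-butyldimethylsilyloxy)-2-methyl-3-(prop-1-en-2-yl)-1-(trimethylsilyloxy)cyclohex-1-ene | C[Si](C)(C)OC1=C(C)[C@H](C(C)=C)C[C@@H](O[Si](C)(C)C(C)(C)C)C1 | intermediate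
9 | allyl bromide | C=CCBr | starting material
10 | lithium (3S,5R)-5-(tert-butyldimethylsilyloxy)-2-methyl-3-(prop-1-en-2-yl)cyclohex-1-en-1-olate | [Li]OC1=C(C)[C@H](C(C)=C)C[C@@H](O[Si](C)(C)C(C)(C)C)C1 | intermediate (not isolated)
11 | (2S,3S,5R)-2-allyl-5-(tert-butyldimethylsilyloxy)-2-methyl-3-(prop-1-en-2-yl)cyclohexan-1-one | O=C1C[C@H](O[Si](C)(C)C(C)(C)C)C[C@@H](C(C)=C)[C@]1(C)CC=C | intermediate
12 | (2S,3S,5R)-5-(tert-butyldimethylsilyloxy)-2-methyl-3-(prop-1-en-2-yl)-2-[3-(4,4,5,5-tetramethyl-1,3,2-dioxaborolan-2-yl)propyl]cyclohexan-1-one | O=C1C[C@H](O[Si](C)(C)C(C)(C)C)C[C@@H](C(C)=C)[C@]1(C)CCCB2OC(C)(C)C(C)(C)O2 | intermediate (not isolated)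
13 | (2S,3S,5R)-5-(tert-butyldimethylsilyloxy)-2-(3-hydroxypropyl)-2-methyl-3-(prop-1-en-2-yl)cyclohexan-1-one | O=C1C[C@H](O[Si](C)(C)C(C)(C)C)C[C@@H](C(C)=C)[C@]1(C)CCCO | intermediate
14 | (2S,3S,5R)-5-(tert-butyldimethylsilyloxy)-2-[3-(tert-butyldimethylsilyloxy)propyl]-2-methyl-3-(prop-1-en-2-yl)cyclohexan-1-one | O=C1C[C@H](O[Si](C)(C)C(C)(C)C)C[C@@H](C(C)=C)[C@]1(C)CCCO[Si](C)(C)C(C)(C)C | intermediate
15 | hydrazone of 14 | NN=C1C[C@H](O[Si](C)(C)C(C)(C)C)C[C@@H](C(C)=C)[C@]1(C)CCCO[Si](C)(C)C(C)(C)C | intermediate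
16 | (3R,5S,6S)-3-(tert-butyldimethylsilyloxy)-6-[3-(tert-butyldimethylsilyloxy)propyl]-1-iodo-6-methyl-5-(prop-1-en-2-yl)cyclohex-1-ene | IC1=C[C@H](O[Si](C)(C)C(C)(C)C)C[C@@H](C(C)=C)[C@]1(C)CCCO[Si](C)(C)C(C)(C)C | intermediate
17 | dimethyl squarate (3,4-dimethoxycyclobut-3-ene-1,2-dione) | COC1=C(OC)C(=O)C1=O | starting material
18 | isopropylmagnesium chloride | CC(C)[Mg]Cl | starting material
19 | 4-hydroxy-2,3-dimethoxy-4-(propan-2-yl)cyclobut-2-en-1-one (racemic) | COC1=C(OC)C(O)(C(C)C)C1=O | intermediate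
20 | 2,3-dimethoxy-4-oxo-1-(propan-2-yl)cyclobut-2-en-1-yl trifluoroacetate | COC1=C(OC)C(OC(=O)C(F)(F)F)(C(C)C)C1=O | intermediate (not isolated)
21 | 3-methoxy-4-(propan-2-yl)cyclobut-3-ene-1,2-dione | COC1=C(C(C)C)C(=O)C1=O | intermediate
22 | [(3R,5S,6S)-3-(tert-butyldimethylsilyloxy)-6-[3-(tert-butyldimethylsilyloxy)propyl]-6-methyl-5-(prop-1-en-2-yl)cyclohex-1-en-1-yl]lithium | [Li]C1=C[C@H](O[Si](C)(C)C(C)(C)C)C[C@@H](C(C)=C)[C@]1(C)CCCO[Si](C)(C)C(C)(C)C | intermediate (not isolated)
23 | 4-hydroxy-3-methoxy-2-(propan-2-yl)-4-[(3R,5S,6S)-cyclohexenyl]cyclobut-2-en-1-one (cyclohexenyl group as in 16; carbinol epimers) | COC1=C(C(C)C)C(=O)C1(O)C2=C[C@H](O[Si](C)(C)C(C)(C)C)C[C@@H](C(C)=C)[C@]2(C)CCCO[Si](C)(C)C(C)(C)C | intermediate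
24 | (Z)-dienylketene: 4-hydroxy-3-methoxy-2-(propan-2-yl)-4-(cyclohexenyl)buta-1,3-dien-1-one, cyclohexenyl cis to the ketene-bearing carbon | O=C=C(C(C)C)/C(OC)=C(/O)C1=C[C@H](O[Si](C)(C)C(C)(C)C)C[C@@H](C(C)=C)[C@]1(C)CCCO[Si](C)(C)C(C)(C)C | intermediate (not isolated)
25 | ring-C cyclohexa-2,4-dienone (C14 ketone, C8–H sp3, C11 enol), ring-B centres as in 26 | C=C(C)[C@@H]1C[C@@H](O[Si](C)(C)C(C)(C)C)C2C(=O)C(C(C)C)=C(OC)C(O)=C2[C@@]1(C)CCCO[Si](C)(C)C(C)(C)C | intermediate (not isolated)
26 | (1S,2S,4R)-4-(tert-butyldimethylsilyloxy)-1-[3-(tert-butyldimethylsilyloxy)propyl]-7-methoxy-1-methyl-6-(propan-2-yl)-2-(prop-1-en-2-yl)-1,2,3,4-tetrahydronaphthalene-5,8-diol | C=C(C)[C@@H]1C[C@@H](O[Si](C)(C)C(C)(C)C)c2c(O)c(C(C)C)c(OC)c(O)c2[C@@]1(C)CCCO[Si](C)(C)C(C)(C)C | intermediate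
27 | (5R,7S,8S)-5-(tert-butyldimethylsilyloxy)-8-[3-(tert-butyldimethylsilyloxy)propyl]-2-methoxy-8-methyl-3-(propan-2-yl)-7-(prop-1-en-2-yl)-5,6,7,8-tetrahydronaphthalene-1,4-dione | C=C(C)[C@@H]1C[C@@H](O[Si](C)(C)C(C)(C)C)C2=C(C(=O)C(OC)=C(C(C)C)C2=O)[C@@]1(C)CCCO[Si](C)(C)C(C)(C)C | intermediate
28 | (5R,7S,8S)-5-hydroxy-8-(3-hydroxypropyl)-2-methoxy-8-methyl-3-(propan-2-yl)-7-(prop-1-en-2-yl)-5,6,7,8-tetrahydronaphthalene-1,4-dione | C=C(C)[C@@H]1C[C@@H](O)C2=C(C(=O)C(OC)=C(C(C)C)C2=O)[C@@]1(C)CCCO | intermediate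
29 | 3-[(1S,2S)-7-methoxy-1-methyl-4,5,8-trioxo-6-(propan-2-yl)-2-(prop-1-en-2-yl)-1,2,3,4,5,8-hexahydronaphthalen-1-yl]propanal | C=C(C)[C@@H]1CC(=O)C2=C(C(=O)C(OC)=C(C(C)C)C2=O)[C@@]1(C)CCC=O | intermediate
30 | 3-[(1S,2S)-7-methoxy-1-methyl-4,5,8-trioxo-6-(propan-2-yl)-2-(prop-1-en-2-yl)-1,2,3,4,5,8-hexahydronaphthalen-1-yl]propanoic acid | C=C(C)[C@@H]1CC(=O)C2=C(C(=O)C(OC)=C(C(C)C)C2=O)[C@@]1(C)CCC(=O)O | intermediate
31 | 3-[(1S,2S)-5,8-dihydroxy-7-methoxy-1-methyl-4-oxo-6-(propan-2-yl)-2-(prop-1-en-2-yl)-1,2,3,4-tetrahydronaphthalen-1-yl]propanoic acid | C=C(C)[C@@H]1CC(=O)c2c(O)c(C(C)C)c(OC)c(O)c2[C@@]1(C)CCC(=O)O | target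

Total step count: 18.
Longest linear sequence: 16 steps (steps 1–9 and 12–18, from (R)-carvone); the cyclobutenedione branch is 2 steps (10–11).

Steps most likely to fail

Step 12 (fragment union). The congested alkenyllithium, with lithium on C9 next to quaternary C10, may add to the dione too slowly, so that proton transfer, electron transfer or attack at the vinylogous ester carbonyl competes. The fallback sets out from alkenyllithium 22 (made from 16 as in step 12), builds ring C by a Dötz benzannulation and rejoins the route at quinone 27, bypassing steps 12–14. Addition of 22 to Cr(CO)6 in Et2O and O-methylation of the acyl chromate with Me3OBF4 would give the pentacarbonyl[methoxy(alkenyl)carbene]chromium complex F1. Heating F1 with 3-methylbut-1-yne in THF at 55 °C places the isopropyl-bearing alkyne carbon next to the CO-derived carbon C14, and work-up with (NH4)2Ce(NO3)6 in MeCN/H2O at 0 °C should give the 12-unsubstituted 11,14-quinone F2. Nucleophilic epoxidation of its C12=C13 bond (H2O2, Na2CO3, THF/H2O, 0 °C; the tetrasubstituted C8=C9 bond is shielded) would give the epoxyquinone F3. Isomerisation with catalytic camphorsulfonic acid in CH2Cl2 would give the 12-hydroxyquinone F4, and O-methylation with TMSCHN2 in MeOH/toluene would give 27.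

Step 9 (vinyl iodide, together with the hydrazone of step 8). Condensation at the hindered carbonyl may stall, and azine formation or geminal di-iodination may take over in the iodine oxidation. The fallback sets out from ketone 14 and rejoins at alkenyllithium 22. Deprotonation at C8, the only enolisable position, with KN(SiMe3)2 and trapping with PhNTf2 (THF, −78 °C) would give the enol triflate F5. Stannylation with Me3SnSnMe3, Pd(PPh3)4 and LiCl in dioxane at 90 °C would give the alkenylstannane F6, and tin–lithium exchange with MeLi in THF at −78 °C delivers 22, which is added to 21 as in step 12.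

Step 6 (chemoselective hydroboration). Selectivity may erode through borylation of the isopropenyl group, rhodium hydride isomerisation of the allyl group or carbonyl reduction. The fallback sets out from allyl ketone 11 and rejoins at alcohol 13, distinguishing the two alkenes by metathesis reactivity. Cross-metathesis of 11 with vinylboronic acid pinacol ester (second-generation Grubbs catalyst, RuCl2(=CHPh)(H2IMes)(PCy3), CH2Cl2, 40 °C) engages only the monosubstituted alkene and would give the (E)-alkenyl boronate F7. Perborate oxidation (NaBO3·4H2O, THF/H2O) gives the keto aldehyde F8, and NaBH4 in MeOH/THF at −78 °C reduces the aldehyde but not the hindered ketone, giving 13.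

Further compounds
F1 | step 12 | pentacarbonyl{methoxy[(3R,5S,6S)-3-(tert-butyldimethylsilyloxy)-6-[3-(tert-butyldimethylsilyloxy)propyl]-6-methyl-5-(prop-1-en-2-yl)cyclohex-1-en-1-yl]methylidene}chromium | COC(=[Cr])C1=C[C@H](O[Si](C)(C)C(C)(C)C)C[C@@H](C(C)=C)[C@]1(C)CCCO[Si](C)(C)C(C)(C)C.[C-]#[O+].[C-]#[O+].[C-]#[O+].[C-]#[O+].[C-]#[O+]
F2 | step 12 | (5R,7S,8S)-5-(tert-butyldimethylsilyloxy)-8-[3-(tert-butyldimethylsilyloxy)propyl]-8-methyl-3-(propan-2-yl)-7-(prop-1-en-2-yl)-5,6,7,8-tetrahydronaphthalene-1,4-dione | C=C(C)[C@@H]1C[C@@H](O[Si](C)(C)C(C)(C)C)C2=C(C(=O)C=C(C(C)C)C2=O)[C@@]1(C)CCCO[Si](C)(C)C(C)(C)C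
F3 | step 12 | 2,3-epoxide of F2 (oxirane across C12–C13, epimers) | C=C(C)[C@@H]1C[C@@H](O[Si](C)(C)C(C)(C)C)C2=C(C(=O)C3OC3(C(C)C)C2=O)[C@@]1(C)CCCO[Si](C)(C)C(C)(C)C
F4 | step 12 | (5R,7S,8S)-5-(tert-butyldimethylsilyloxy)-8-[3-(tert-butyldimethylsilyloxy)propyl]-2-hydroxy-8-methyl-3-(propan-2-yl)-7-(prop-1-en-2-yl)-5,6,7,8-tetrahydronaphthalene-1,4-dione | C=C(C)[C@@H]1C[C@@H](O[Si](C)(C)C(C)(C)C)C2=C(C(=O)C(O)=C(C(C)C)C2=O)[C@@]1(C)CCCO[Si](C)(C)C(C)(C)C
F5 | step 9 | (3R,5S,6S)-3-(tert-butyldimethylsilyloxy)-6-[3-(tert-butyldimethylsilyloxy)propyl]-6-methyl-5-(prop-1-en-2-yl)cyclohex-1-en-1-yl trifluoromethanesulfonate | O=S(=O)(OC1=C[C@H](O[Si](C)(C)C(C)(C)C)C[C@@H](C(C)=C)[C@]1(C)CCCO[Si](C)(C)C(C)(C)C)C(F)(F)F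
F6 | step 9 | [(3R,5S,6S)-3-(tert-butyldimethylsilyloxy)-6-[3-(tert-butyldimethylsilyloxy)propyl]-6-methyl-5-(prop-1-en-2-yl)cyclohex-1-en-1-yl]trimethylstannane | C[Sn](C)(C)C1=C[C@H](O[Si](C)(C)C(C)(C)C)C[C@@H](C(C)=C)[C@]1(C)CCCO[Si](C)(C)C(C)(C)C
F7 | step 6 | (2S,3S,5R)-5-(tert-butyldimethylsilyloxy)-2-methyl-3-(prop-1-en-2-yl)-2-[(E)-3-(4,4,5,5-tetramethyl-1,3,2-dioxaborolan-2-yl)prop-2-en-1-yl]cyclohexan-1-one | O=C1C[C@H](O[Si](C)(C)C(C)(C)C)C[C@@H](C(C)=C)[C@]1(C)C/C=C/B2OC(C)(C)C(C)(C)O2
F8 | step 6 | 3-[(1S,4R,6S)-4-(tert-butyldimethylsilyloxy)-1-methyl-2-oxo-6-(prop-1-en-2-yl)cyclohexyl]propanal | O=C1C[C@H](O[Si](C)(C)C(C)(C)C)C[C@@H](C(C)=C)[C@]1(C)CCC=O
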